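**Remark (assumption):** gibberellane numbering (C1–C19) is used for every intermediate; α is the face of the lactone bridge, and β is the face of H-5, H-9, the C7 carboxyl, the C15–C16 bridge and the 2-, 3- and 12-hydroxyls, as read from the SMILES. TBS = tert-butyldimethylsilyl, TMSE = 2-(trimethylsilyl)ethyl.

**Retrosynthetic overview**
1. GA50 ⇐ Δ1-3-oxo-19,10-lactone 30, by C2 enolate hydroxylation, C3 reduction and fluoride deprotection.
2. 30 ⇐ ring A enone 28: the C4–C19 bond is made by C-acylation of the C4 dienolate with a carbonate held on O10. The trans A/B fusion locks O10 axial on ring A, cis-1,3 to C4 across C5, so the γ-lactone (C4–C19–O–C10–C5) can only close on the α face and fixes the quaternary C4.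
3. Ring A ⇐ ring-closing metathesis (C1=C2) after double vinylation of the C10 ketone and a C3 Weinreb amide; ring B ⇐ intramolecular Stetter reaction (C10–C9).
4. Ring D ⇐ gold-catalysed Conia-ene cyclisation (C13–C16); quaternary C8 and the C4–C7/C10 chain ⇐ tandem Michael addition/Ireland–Claisen rearrangement on an (R)-cyclohexenyl enoate.
5. Order of ring formation: C (starting ring) → D → B → A → lactone; one CBS reduction supplies the absolute configuration.

Key step: step 17

**Step 1**
Reactants: 1 3-ethoxycyclohex-2-en-1-one; 2 trimethyl(prop-1-yn-1-yl)silane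
Product: 5 3-[3-(trimethylsilyl)prop-2-yn-1-yl]cyclohex-2-en-1-one, via propargylic lithium reagent 3 (not isolated), via lithium alkoxide adduct 4 (not isolated)
Conditions: 2, n-BuLi, THF, −78 to −20 °C; 1, −78 °C; then 1 M HCl, 0 °C
Reagents that add atoms: water, O
Why: Stork–Danheiser sequence: the silyl-capped propargylic lithium reagent should add 1,2 to the vinylogous ester and acid hydrolysis with allylic transposition should give the 3-substituted enone; no stereocentre is formed.

**Step 2**
Reactants: 5 3-[3-(trimethylsilyl)prop-2-yn-1-yl]cyclohex-2-en-1-one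
Product: 6 (R)-3-[3-(trimethylsilyl)prop-2-yn-1-yl]cyclohex-2-en-1-ol
Conditions: (S)-2-methyl-CBS-oxazaborolidine (20 mol %), catecholborane, toluene, −78 °C
Reagents that add atoms: none
Why: Corey–Bakshi–Shibata reduction: with the alkenyl arm as the large group the (S)-catalyst should give the (R)-carbinol (future C11), and catecholborane leaves the alkynylsilane untouched.

**Step 3**
Reactants: 7 methyl (E)-4,4-dimethoxybut-2-enoate
Product: 8 (E)-4,4-dimethoxybut-2-enoic acid
Conditions: LiOH, THF/H2O, 0 °C to rt; cold 1 M HCl to pH 4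
Reagents that add atoms: lithium hydroxide, [Li+].[OH-]
Why: Saponification of the methyl ester; the dimethyl acetal is stable to base and to the brief cold acidification.

**Step 4**
Reactants: 6 (R)-3-[3-(trimethylsilyl)prop-2-yn-1-yl]cyclohex-2-en-1-ol; 8 (E)-4,4-dimethoxybut-2-enoic acid
Product: 9 (R)-3-[3-(trimethylsilyl)prop-2-yn-1-yl]cyclohex-2-en-1-yl (E)-4,4-dimethoxybut-2-enoate
Conditions: DCC, DMAP (cat.), CH2Cl2, 0 °C to rt
Reagents that add atoms: none
Why: Steglich esterification; the carbinol centre is not touched, so its configuration is retained.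

**Step 5**
Reactants: 9 (R)-3-[3-(trimethylsilyl)prop-2-yn-1-yl]cyclohex-2-en-1-yl (E)-4,4-dimethoxybut-2-enoate; 10 N-methoxy-N-methylpropanamide
Product: 15 3-(dimethoxymethyl)-5-[methoxy(methyl)amino]-4-methyl-5-oxo-2-[(1R)-1-(prop-2-yn-1-yl)cyclohex-2-en-1-yl]pentanoic acid (C4/C5/C6 epimer mixture), via lithium amide enolate 11 (not isolated), via lithium ester enolate 12 (not isolated), via silyl ketene acetal 13 (not isolated), via trimethylsilyl ester 14 (not isolated)
Conditions: 10, LiN(i-Pr)2, THF, −78 °C; 9, −78 °C; Me3SiCl/Et3N, −78 to 50 °C; then 1 M NaOH, MeOH, rt; 1 M HCl to pH 3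
Reagents that add atoms: none
Why: Tandem Michael addition–Ireland–Claisen rearrangement: the amide enolate adds to the enoate β-carbon (C5), the ester enolate is silylated, and the suprafacial [3,3] shift should transfer the carbinol configuration to the quaternary C8 (C6 enters on the face the oxygen leaves); the basic work-up also removes the alkynyl silyl group, and the C4, C5 and C6 centres are reset later (steps 14 and 17).

**Step 6**
Reactants: 15 the Claisen acid
Product: 16 2-(trimethylsilyl)ethyl ester of 15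
Conditions: Me3SiCH2CH2OH, EDC·HCl, DMAP, CH2Cl2, rt
Reagents that add atoms: 2-(trimethylsilyl)ethanol, OCC[Si](C)(C)C
Why: Carbodiimide esterification installs a hindered, fluoride-labile ester that should survive the later base, hydride and organometallic steps.

**Step 7**
Reactants: 16 the TMSE ester (ring C cyclohexene)
Product: 17 (4R)-4-(prop-2-yn-1-yl)cyclohex-2-en-1-one carrying the C6 chain at C4 (ring C enone with C12=O)
Conditions: CrO3, 3,5-dimethylpyrazole, CH2Cl2, −20 °C
Reagents that add atoms: chromium trioxide, O=[Cr](=O)=O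
Why: Allylic oxidation with the CrO3–dimethylpyrazole complex: C12 is the only allylic CH2 of the ring alkene (C8 is quaternary), so the enone C12(=O)–C11=C9 should form regioselectively.

**Step 8**
Reactants: 17 the ring C enone
Product: 18 cross-conjugated TBS dienol ether of 17 (C12–OTBS with C12=C13 and C9=C11)
Conditions: TBSOTf, Et3N, CH2Cl2, −78 °C
Reagents that add atoms: tert-butyldimethylsilyl trifluoromethanesulfonate, CC(C)(C)[Si](C)(C)OS(=O)(=O)C(F)(F)F
Why: Soft enolisation: the γ-carbon of the enone (C8) is quaternary, so the enone can only enolise towards C13 and the 2-silyloxydiene forms regiospecifically, while ester, amide and (at −78 °C) acetal are not affected.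

**Step 9**
Reactants: 18 the TBS dienol ether
Product: 19 7-methylidenebicyclo[3.2.1]oct-3-en-2-one (rings C/D) carrying the C6 chain at bridgehead C8
Conditions: Ph3PAuCl (5 mol %), AgBF4 (5 mol %), toluene/MeOH 10:1, rt
Reagents that add atoms: none
Why: Gold-catalysed Conia-ene-type 5-exo-dig carbocyclisation of a silyl enol ether onto a terminal alkyne (methanol takes the silyl group): C13 attacks C16 and closes ring D with the exocyclic methylene, the bridgehead C13 configuration being dictated by the propargyl arm on C8.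

**Step 10**
Reactants: 19 the bicyclic enone acetal
Product: 20 the corresponding C10 aldehyde
Conditions: 1 M HCl, THF, rt
Reagents that add atoms: water, O
Why: Mild acetal hydrolysis; the TMSE ester, the enone and the 1,1-disubstituted alkene tolerate dilute acid.

**Step 11**
Reactants: 20 the C10 aldehyde
Product: 21 tricyclic B/C/D diketone (C10 and C12 ketones; 9β-H; C5/C6 epimer mixture)
Conditions: 2-(pentafluorophenyl)-6,7-dihydro-5H-pyrrolo[2,1-c][1,2,4]triazol-2-ium tetrafluoroborate (20 mol %), KN(SiMe3)2 (20 mol %), toluene, rt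
Reagents that add atoms: none
Why: Intramolecular Stetter reaction: the Breslow intermediate (C10 acyl anion equivalent) adds 5-exo to the enone β-carbon C9 and closes ring B; the three-atom tether from C8 can only reach its own face of C9, so the B/C fusion is cis (9β-H).

**Step 12**
Reactants: 21 the tricyclic diketone
Product: 22 the 12β-alcohol (C10 ketone retained)
Conditions: (S)-2-methyl-CBS-oxazaborolidine (1 equiv), catecholborane, toluene, −78 to −40 °C
Reagents that add atoms: none
Why: Corey–Bakshi–Shibata reduction under catalyst control: the C12 ketone (one CH2 flank, one branched flank) should react in preference to the doubly α-branched C10 cyclopentanone, and the (S)-catalyst (large group = bridgehead C13) should give the equatorial 12β-alcohol.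

**Step 13**
Reactants: 22 the 12β-alcohol
Product: 23 the 12β-OTBS ether
Conditions: TBSOTf, 2,6-lutidine, CH2Cl2, −78 °C
Reagents that add atoms: tert-butyldimethylsilyl trifluoromethanesulfonate, CC(C)(C)[Si](C)(C)OS(=O)(=O)C(F)(F)F
Why: Silylation of the secondary alcohol at −78 °C, where the hindered C10 ketone is not enolised.

**Step 14**
Reactants: 23 the 12β-OTBS ketone (C5/C6 epimer mixture)
Product: 24 the same ketone with the C5 side chain α and the C6 ester β
Conditions: t-BuOK (0.3 equiv), t-BuOH/THF, 0 °C to rt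
Reagents that add atoms: none
Why: Equilibration through the C10 ketone enolate (C5) and the ester enolate (C6): the ester should settle on the convex β face of the cis-fused B/C system and the C5 chain trans to it, which converges the epimers from step 5.

**Step 15**
Reactants: 24 the equilibrated ketone
Product: 27 10β-vinyl 10α-phenyl carbonate with a vinyl ketone at C3 (C4 epimers), via bis(bromomagnesium) adduct 25 (not isolated), via carbonate amide adduct 26 (not isolated)
Conditions: CH2=CHMgBr (4 equiv), CeCl3 (4 equiv), THF, −78 to 0 °C; then PhOC(O)Cl, −78 to 0 °C; inverse quench into cold 1 M HCl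
Reagents that add atoms: vinylmagnesium bromide, C=C[Mg]Br; phenyl chloroformate, O=C(Cl)Oc1ccccc1
Why: Organocerium addition: vinyl should attack the C10 ketone from the convex β face, anti to the α-oriented C5 chain and to C11 (setting 10α-O), while the Weinreb amide is held as its tetrahedral adduct; the tertiary alkoxide is acylated in situ by the chloroformate and the acidic quench releases the vinyl ketone.

**Step 16**
Reactants: 27 the bis-vinyl carbonate
Product: 28 ring A enone: Δ1-3-ketone with 4-methyl (both epimers), 5β-H, 10α-OC(=O)OPh, 12β-OTBS, 16-methylidene and the TMSE ester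
Conditions: second-generation Grubbs catalyst (5 mol %), CH2Cl2 (5 mM), 40 °C
Reagents that add atoms: none
Why: Ring-closing metathesis between the two monosubstituted vinyl groups closes ring A as the cyclohexenone (C1=C2); the hindered 1,1-disubstituted C16 methylene should not compete.

**Step 17**
Reactants: 28 the ring A enone phenyl carbonate
Product: 30 Δ1-3-oxo-19,10-lactone (12β-OTBS, TMSE ester), via lithium dienolate 29 (not isolated)
Conditions: LiN(SiMe3)2 (1.2 equiv), THF, −78 to 0 °C; aq. NH4Cl
Reagents that add atoms: none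
Why: LiN(SiMe3)2 removes the only acidic ketone proton, H-4 (C2 is vinylic and the γ-carbon C10 is quaternary), to give the cross-conjugated dienolate 29, whose carbon C4 attacks the carbonate carbonyl C19 held on O10, and phenoxide leaves. The closest known reaction type is the intramolecular Claisen (Dieckmann-type) C-acylation of a ketone enolate by a carbonate to give a β-keto lactone. The γ-lactone ring (C4–C19–O–C10–C5) closes in a 5-exo-trig mode at the carbonyl carbon and completes the 2-oxabicyclo[3.2.1]octane of ring A and the lactone. The new quaternary centre C4 is controlled by the tether: O10 is axial on the α face of ring A (locked by the trans A/B fusion), so C19 can only bond to the α face of C4 and the methyl group becomes β, whichever C4 epimer of 28 is used. The step needs C- over O-acylation and C4 over C6 selectivity: the five-membered C-acylation should be favoured over the seven-membered enol carbonate, and the C6 ester proton is far less acidic than H-4. Phenoxide is a poor nucleophile, so the non-enolisable β-keto lactone should survive.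

**Step 18**
Reactants: 30 the Δ1-3-oxo lactone
Product: 32 2β-hydroxy-3-oxo lactone, via potassium enolate 31 (not isolated)
Conditions: K-Selectride (KBH(s-Bu)3, 1.1 equiv), THF, −78 °C; then (±)-trans-3-phenyl-2-(phenylsulfonyl)oxaziridine, −78 to −40 °C; aq. NH4Cl
Reagents that add atoms: 3-phenyl-2-(phenylsulfonyl)oxaziridine, O=S(=O)(c1ccccc1)N1OC1c1ccccc1
Why: Conjugate reduction of the β-unsubstituted cyclohexenone gives the C2 enolate regiospecifically, and Davis oxidation of this enolate should occur on the exo (β) face, opposite to the lactone bridge, to give the 2β-hydroxy ketone.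

**Step 19**
Reactants: 32 the 2β-hydroxy-3-oxo lactone
Product: 33 2β,3β-diol (12β-OTBS, TMSE ester)
Conditions: K-Selectride (KBH(s-Bu)3, 3 equiv), THF, −78 °C; aq. NH4Cl
Reagents that add atoms: none
Why: Bulky-hydride reduction of the 3-ketone: equatorial attack, as in reductions of 3-oxo-gibberellins with this reagent, should give the axial 3β-alcohol, cis to the 2β-hydroxyl.

**Step 20**
Reactants: 33 the protected diol
Product: 34 GA50
Conditions: n-Bu4NF, THF, rt to 40 °C; dilute HCl to pH 3
Reagents that add atoms: none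
Why: Fluoride cleaves the silyl ether and, by β-elimination, the 2-(trimethylsilyl)ethyl ester; the β-hydroxy lactone is not exposed to aqueous alkali.

**Compound list**
1 | 3-ethoxycyclohex-2-en-1-one | CCOC1=CC(=O)CCC1 | starting material
2 | trimethyl(prop-1-yn-1-yl)silane | CC#C[Si](C)(C)C | starting material
3 | [3-(trimethylsilyl)prop-2-yn-1-yl]lithium | [Li]CC#C[Si](C)(C)C | intermediate
4 | lithium 3-ethoxy-1-[3-(trimethylsilyl)prop-2-yn-1-yl]cyclohex-2-en-1-olate (racemic) | CCOC1=CC(O[Li])(CC#C[Si](C)(C)C)CCC1 | intermediate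
5 | 3-[3-(trimethylsilyl)prop-2-yn-1-yl]cyclohex-2-en-1-one | O=C1C=C(CC#C[Si](C)(C)C)CCC1 | intermediate
6 | (R)-3-[3-(trimethylsilyl)prop-2-yn-1-yl]cyclohex-2-en-1-ol | O[C@H]1C=C(CC#C[Si](C)(C)C)CCC1 | intermediate
7 | methyl (E)-4,4-dimethoxybut-2-enoate | COC(=O)/C=C/C(OC)OC | starting material
8 | (E)-4,4-dimethoxybut-2-enoic acid | OC(=O)/C=C/C(OC)OC | intermediate
9 | (R)-3-[3-(trimethylsilyl)prop-2-yn-1-yl]cyclohex-2-en-1-yl (E)-4,4-dimethoxybut-2-enoate | COC(OC)/C=C/C(=O)O[C@H]1C=C(CC#C[Si](C)(C)C)CCC1 | intermediate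
10 | N-methoxy-N-methylpropanamide | CCC(=O)N(C)OC | starting material
11 | lithium enolate of 10 | CC=C(O[Li])N(C)OC | intermediate
12 | lithium ester enolate of the Michael adduct (allylic ester of 6) | [Li]OC(=CC(C(OC)OC)C(C)C(=O)N(C)OC)O[C@H]1C=C(CC#C[Si](C)(C)C)CCC1 | intermediate
13 | trimethylsilyl ketene acetal of the Michael adduct | C[Si](C)(C)OC(=CC(C(OC)OC)C(C)C(=O)N(C)OC)O[C@H]1C=C(CC#C[Si](C)(C)C)CCC1 | intermediate
14 | trimethylsilyl ester after [3,3] shift (C8 quaternary, R; alkyne still silylated) | C[Si](C)(C)C#CC[C@]1(C(C(=O)O[Si](C)(C)C)C(C(OC)OC)C(C)C(=O)N(C)OC)CCCC=C1 | intermediate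
15 | 3-(dimethoxymethyl)-5-[methoxy(methyl)amino]-4-methyl-5-oxo-2-[(1R)-1-(prop-2-yn-1-yl)cyclohex-2-en-1-yl]pentanoic acid (epimers at C4, C5, C6) | C#CC[C@]1(C(C(=O)O)C(C(OC)OC)C(C)C(=O)N(C)OC)CCCC=C1 | intermediate
16 | 2-(trimethylsilyl)ethyl ester of 15 | C#CC[C@]1(C(C(=O)OCC[Si](C)(C)C)C(C(OC)OC)C(C)C(=O)N(C)OC)CCCC=C1 | intermediate
17 | (4R)-4-(prop-2-yn-1-yl)cyclohex-2-en-1-one with the C6 chain at C4 (C12 ketone) | C#CC[C@]1(C(C(=O)OCC[Si](C)(C)C)C(C(OC)OC)C(C)C(=O)N(C)OC)CCC(=O)C=C1 | intermediate
18 | cross-conjugated TBS dienol ether of 17 | C#CC[C@]1(C(C(=O)OCC[Si](C)(C)C)C(C(OC)OC)C(C)C(=O)N(C)OC)CC=C(O[Si](C)(C)C(C)(C)C)C=C1 | intermediate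
19 | 7-methylidenebicyclo[3.2.1]oct-3-en-2-one (rings C/D) with the acetal chain at bridgehead C8 | C=C1C[C@]2(C(C(=O)OCC[Si](C)(C)C)C(C(OC)OC)C(C)C(=O)N(C)OC)C[C@H]1C(=O)C=C2 | intermediate
20 | C10 aldehyde of 19 | C=C1C[C@]2(C(C(=O)OCC[Si](C)(C)C)C(C=O)C(C)C(=O)N(C)OC)C[C@H]1C(=O)C=C2 | intermediate
21 | tricyclic B/C/D 10,12-diketone, 9β-H (C5/C6 epimers) | C=C1C[C@]23C[C@H]1C(=O)C[C@H]2C(=O)C(C(C)C(=O)N(C)OC)C3C(=O)OCC[Si](C)(C)C | intermediate
22 | 12β-hydroxy 10-ketone | C=C1C[C@]23C[C@H]1[C@H](O)C[C@H]2C(=O)C(C(C)C(=O)N(C)OC)C3C(=O)OCC[Si](C)(C)C | intermediate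
23 | 12β-OTBS 10-ketone (C5/C6 epimers) | C=C1C[C@]23C[C@H]1[C@H](O[Si](C)(C)C(C)(C)C)C[C@H]2C(=O)C(C(C)C(=O)N(C)OC)C3C(=O)OCC[Si](C)(C)C | intermediate
24 | 12β-OTBS 10-ketone, C5 chain α, C6 ester β | C=C1C[C@]23C[C@H]1[C@H](O[Si](C)(C)C(C)(C)C)C[C@H]2C(=O)[C@@H](C(C)C(=O)N(C)OC)[C@@H]3C(=O)OCC[Si](C)(C)C | intermediate
25 | bis(bromomagnesium) adduct after double vinyl addition | C=C1C[C@]23C[C@H]1[C@H](O[Si](C)(C)C(C)(C)C)C[C@H]2[C@](O[Mg]Br)(C=C)[C@@H](C(C)C(O[Mg]Br)(C=C)N(C)OC)[C@@H]3C(=O)OCC[Si](C)(C)C | intermediate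
26 | 10α-phenyl carbonate with the amide adduct still intact | C=C1C[C@]23C[C@H]1[C@H](O[Si](C)(C)C(C)(C)C)C[C@H]2[C@](OC(=O)Oc4ccccc4)(C=C)[C@@H](C(C)C(O[Mg]Br)(C=C)N(C)OC)[C@@H]3C(=O)OCC[Si](C)(C)C | intermediate
27 | 10β-vinyl 10α-phenyl carbonate with vinyl ketone side chain (C4 epimers) | C=C1C[C@]23C[C@H]1[C@H](O[Si](C)(C)C(C)(C)C)C[C@H]2[C@](OC(=O)Oc4ccccc4)(C=C)[C@@H](C(C)C(=O)C=C)[C@@H]3C(=O)OCC[Si](C)(C)C | intermediate
28 | tetracyclic Δ1-3-ketone, 4-methyl (C4 epimers), 5β-H, 10α-OC(=O)OPh, 12β-OTBS, TMSE 7-oate | C=C1C[C@]23C[C@H]1[C@H](O[Si](C)(C)C(C)(C)C)C[C@H]2[C@]1(OC(=O)Oc4ccccc4)C=CC(=O)C(C)[C@H]1[C@@H]3C(=O)OCC[Si](C)(C)C | intermediate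
29 | lithium cross-conjugated dienolate of 28 (C3–OLi, C3=C4) | C=C1C[C@]23C[C@H]1[C@H](O[Si](C)(C)C(C)(C)C)C[C@H]2[C@]1(OC(=O)Oc4ccccc4)C=CC(O[Li])=C(C)[C@H]1[C@@H]3C(=O)OCC[Si](C)(C)C | intermediate
30 | Δ1-3-oxo-19,10-lactone, 12β-OTBS, TMSE 7-oate | C=C1C[C@]23C[C@H]1[C@H](O[Si](C)(C)C(C)(C)C)C[C@H]2[C@@]12C=CC(=O)[C@@](C)(C(=O)O1)[C@H]2[C@@H]3C(=O)OCC[Si](C)(C)C | intermediate
31 | potassium C2 enolate of the 1,2-dihydro-3-oxo lactone | C=C1C[C@]23C[C@H]1[C@H](O[Si](C)(C)C(C)(C)C)C[C@H]2[C@@]12CC=C(O[K])[C@@](C)(C(=O)O1)[C@H]2[C@@H]3C(=O)OCC[Si](C)(C)C | intermediate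
32 | 2β-hydroxy-3-oxo-19,10-lactone, 12β-OTBS, TMSE 7-oate | C=C1C[C@]23C[C@H]1[C@H](O[Si](C)(C)C(C)(C)C)C[C@H]2[C@@]12C[C@H](O)C(=O)[C@@](C)(C(=O)O1)[C@H]2[C@@H]3C(=O)OCC[Si](C)(C)C | intermediate
33 | 2β,3β-dihydroxy-19,10-lactone, 12β-OTBS, TMSE 7-oate | C=C1C[C@]23C[C@H]1[C@H](O[Si](C)(C)C(C)(C)C)C[C@H]2[C@@]12C[C@H](O)[C@H](O)[C@@](C)(C(=O)O1)[C@H]2[C@@H]3C(=O)OCC[Si](C)(C)C | intermediate
34 | GA50 (2β,3β,12β-trihydroxy-19,10-lactone 7-oic acid) | C=C1C[C@]23C[C@H]1[C@H](O)C[C@H]2[C@@]12C[C@H](O)[C@H](O)[C@@](C)(C(=O)O1)[C@H]2[C@@H]3C(=O)O | target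

**Step count and risks**
Total step count: 20. Longest linear sequence: 19 steps (steps 1, 2 and 4–20, from 3-ethoxycyclohex-2-en-1-one); step 3 prepares the side fragment.

Steps most likely to fail:

Step 15. The in situ acylation of the hindered tertiary alkoxide may be incomplete, or the amide adduct may collapse early and suffer over-addition. Fallback, setting out from 24: the double vinyl addition (CH2=CHMgBr, CeCl3, THF) is quenched directly into cold dilute HCl to give the vinyl carbinol vinyl ketone F1. Ring-closing metathesis with the second-generation Grubbs catalyst then gives the 10α-hydroxy enone F2. The tertiary alcohol is acylated without strong base (Boc2O, DMAP, MeCN) to the O10 tert-butyl carbonate F3. F3 is cyclised with LiN(SiMe3)2 as in step 17, with tert-butoxide as leaving group, and the route is rejoined at 30.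

Step 11. Formation of the Breslow intermediate from the α-branched aldehyde may be slow, so that aldol-type self-condensation competes. Fallback, setting out from 20: radical hydroacylation instead of carbene umpolung. Photocatalytic hydrogen abstraction from the aldehyde with (n-Bu4N)4W10O32 (2 mol %, MeCN, 390 nm) gives the acyl radical, which should add 5-exo to the enone β-carbon C9 (faster than decarbonylation of a secondary acyl radical). This gives 21 directly and makes no new compound (F0).

Step 12. Discrimination between the two ketones may be insufficient, or hydride may be delivered to the wrong face of C12. Fallback, setting out from 21: substrate-controlled reduction with NaBH4 (MeOH, −78 °C), which should still prefer the less hindered cyclohexanone-type C12 carbonyl. If it gives the axial 12α-alcohol F4, Mitsunobu inversion (4-nitrobenzoic acid, PPh3, diisopropyl azodicarboxylate, THF) gives the 12β 4-nitrobenzoate F5. Methanolysis (K2CO3, MeOH) then returns to the route at 22.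

**Further compounds**
F1 | step 15 | 10α-hydroxy-10β-vinyl compound with vinyl ketone side chain (12β-OTBS, TMSE ester) | C=C1C[C@]23C[C@H]1[C@H](O[Si](C)(C)C(C)(C)C)C[C@H]2[C@](O)(C=C)[C@@H](C(C)C(=O)C=C)[C@@H]3C(=O)OCC[Si](C)(C)C
F2 | step 15 | 10α-hydroxy-Δ1-3-ketone (ring A closed, C4 epimers) | C=C1C[C@]23C[C@H]1[C@H](O[Si](C)(C)C(C)(C)C)C[C@H]2[C@]1(O)C=CC(=O)C(C)[C@H]1[C@@H]3C(=O)OCC[Si](C)(C)C
F3 | step 15 | O10 tert-butyl carbonate of F2 | C=C1C[C@]23C[C@H]1[C@H](O[Si](C)(C)C(C)(C)C)C[C@H]2[C@]1(OC(=O)OC(C)(C)C)C=CC(=O)C(C)[C@H]1[C@@H]3C(=O)OCC[Si](C)(C)C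
F0 | step 11 | none | none
F4 | step 12 | 12α-hydroxy 10-ketone (C12 epimer of 22) | C=C1C[C@]23C[C@H]1[C@@H](O)C[C@H]2C(=O)C(C(C)C(=O)N(C)OC)C3C(=O)OCC[Si](C)(C)C
F5 | step 12 | 12β 4-nitrobenzoate of the 10-ketone | C=C1C[C@]23C[C@H]1[C@H](OC(=O)c4ccc(cc4)[N+](=O)[O-])C[C@H]2C(=O)C(C(C)C(=O)N(C)OC)C3C(=O)OCC[Si](C)(C)C
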